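The runs come from a simulation for an exercise; noise was put on by code.

At the 30.0 h reading the dawn flask stands where it has stood since 4.00 h, with target near 14.2% and starting material near 58.1% of the charge. I carry one number over for you, the target share f, which is target divided by the starting material that has reacted: the chance that a molecule which has left the starting material is found as target. In the dawn flask f is 0.339, about a third.

| setting | dawn | spring | flask |
|---|---|---|---|
| starting material | 0.050 M | 0.050 M | 0.050 M |
| coupling partner | 0.0525 M | 0.10 M | 0.0525 M |
| second substrate | 0.025 M | 0.025 M | 0.0250 M |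
| protic impurity | 2.5 mM | 2.5 mM | 2.50 mM |
| temperature | 0 °C | −5 °C | 0 °C |
| remark | the very flask that is asked about, followed so far | run made earlier |  |
| time |  |  | 40 h |

dawn run (percent of the starting material charged)

| time / h | target / % | starting material / % |
|---|---|---|
| 2.50 | 17.6 | 58.3 |
| 4.00 | 14.6 | 56.7 |
| 8.00 | 15.2 | 57.3 |
| 12.0 | 14.3 | 58.7 |
| 20.0 | 13.7 | 60.3 |
| 30.0 | 13.2 | 57.6 |

spring run (percent of the starting material charged)

| time / min | target / % | starting material / % |
|---|---|---|
| 20.0 | 26.8 | 66.8 |
| 40.0 | 28.8 | 52.3 |
| 60.0 | 27.7 | 46.5 |
| 80.0 | 27.3 | 43.1 |
| 90.0 | 25.2 | 39.7 |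
| 120 | 26.2 | 37.5 |

(readings scatter by 1 percentage point)

- Wednesday's: change nothing and wait 20 h more
- Friday's: at 40 h take out 90% of the target then present, then wait 20 h
- Saturday's: at 40 h raise the temperature by 15 K, then wait 20 h
- Tuesday's: at 40 h add coupling partner, 50.0% of the amount charged, then wait 20 h

- target, in percent of the starting material first charged, at 40 h
- which option adds most target ("none" when 2 percentage points or less is all one gets) (Wednesday's / Friday's / Saturday's / Tuesday's / none)
- target present, with what was taken out counted in, in percent of the starting material first charged, after Friday's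
- target present, with what was taken out counted in, in percent of the starting material first charged, after Saturday's

- removed target is counted in
- the earlier runs were read with a standard deviation of 1 percentage point
- additions bring no volume worth counting

I read this stall as a balance (an equilibrium), not a spent limiting reagent, since the coupling partner charged is more than the reacted starting material, second substrate and protic impurity could take at one each, with at least 0.00406 M over. When you come at 40 h I expect target still near 14.2%, so waiting gains nothing. I leave the heat alone, as I have no run warmer than the dawn flask's 0 °C, and the spring flask differs from the dawn flask in coupling partner as well as temperature, so it can't show me what heat does. Reading the stall as a balance, I expect target taken out to be made again from what it balances with, and the 20 h of waiting is longer than the 4.00 h by which the dawn flask had stalled, so I put Friday's first.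

The forecast parts from me here: it gives 12.5%, 12.4% after Friday's, 9% after Saturday's and picks Tuesday's, holding “there is no equilibrium to pull”.

The flask gives 14.7%, 25.2% after Friday's and 10.1% after Saturday's; the best option is Friday's, adding 11 percentage points.

    target ⇌ isomer of the product (K = 1.89, k = 8.87 × 10⁻⁴ s⁻¹, Ea = 89.0 kJ mol⁻¹, ΔH = 9.00 kJ mol⁻¹)
    coupling partner + protic impurity → quenched reagent (k = 2.11 M⁻¹ s⁻¹, Ea = 51.0 kJ mol⁻¹)
    second substrate ⇌ dormant form (K = 1.01, k = 0.00174 s⁻¹, Ea = 72.0 kJ mol⁻¹, ΔH = −27.0 kJ mol⁻¹)
    starting material + coupling partner ⇌ target (K = 11.5 M⁻¹, k = 0.00674 M⁻¹ s⁻¹, Ea = 42.0 kJ mol⁻¹, ΔH = −34.0 kJ mol⁻¹)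
    second substrate + coupling partner ⇌ second product (K = 33.0 M⁻¹, k = 0.00768 M⁻¹ s⁻¹, Ea = 67.0 kJ mol⁻¹, ΔH = −48.0 kJ mol⁻¹)
    (constants at 0 °C)

In this flask the relaxation half-lives of target with starting material, 0.207 h, and of target with isomer of the product, 0.142 h, are short against the 40 h. Reckoned with f, the flask gives 14.4% of target, and the neighbour with 0.21 M of coupling partner, holding 16.9% of starting material, gives 28.2% against its simulated 28.8%.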